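**Retrosynthetic overview**
- The target is cut at C11'=C12': a last Wittig reaction joins an ε-ring C15 phosphonium salt to a C25 3,4-dihydroxy-β-apocarotenal.
- The C25 aldehyde comes from the C10 trienedial and the 4,5-epoxide of the same C15 salt; base opens the epoxide and turns the ε-ring into the 3,4-cis-dihydroxy-β-ring, so both end groups descend from one ε-ring.
- The C15 salt comes from a cis-3-hydroxy ε-ring vinyl carbinol, made from (R)-α-ionone by vinyl addition, C3 allylic oxidation and catalyst-controlled ketone reduction (oxygenation after cyclisation).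
- (R)-α-Ionone comes from acyclic pseudoionone by one enantioselective proton-initiated cyclisation of the ψ-end to the ε-ring.
- Ring order: the ε-ring is closed first and is the only ring closure; the β-ring is made late from a copy of the ε-ring.

Assumption: pseudoionone is used as its 5E isomer, and the catalyst antipode named in step 4 is the one expected to give 3S; if the observed sense is opposite, the mirror-image catalyst is used. Step 1 uses the catalyst antipode that leads to 6R. Ring positions are given in carotenoid numbering (C1 = CMe2, C5 = ring C-methyl carbon, C6 = carbon bearing the chain).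

**Step 1**
Reactants: 1 (3E,5E)-pseudoionone
Product: 2 (R)-α-ionone
Conditions: IDPi chiral Brønsted acid [imidodiphosphorimidate from two 3,3'-bis(3,5-bis(trifluoromethyl)phenyl)-BINOL units, N-triflyl] (5 mol%, enantiomer giving (R)-α-ionone), (CF3)2CHOH/CH2Cl2 1:4, −30 °C
Reagents that add atoms: none
Why: Proposed new method: the confined chiral acid protonates the terminal trisubstituted alkene at C2, the tertiary C1 cation held as a contact ion pair with the chiral anion is attacked by the C5=C6 bond on one enantioface through a chair-like transition state (setting C6 as R), and the C5 cation loses H4 to the anion before it can equilibrate to the conjugated β-isomer, which is the ε-cyclase sequence; the closest known reaction types are the H3PO4 cyclisation of pseudoionone to racemic α-ionone and IDPi-catalysed asymmetric proton-initiated polyene cyclisation in fluorinated alcohols.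

**Step 2**
Reactants: 2 (R)-α-ionone; 3 vinylmagnesium bromide (CH2=CHMgBr)
Product: 4 (1E)-3-methyl-1-[(1R)-2,6,6-trimethylcyclohex-2-en-1-yl]penta-1,4-dien-3-ol (both carbinol epimers)
Conditions: 3 (1.3 equiv), THF, −30 to 0 °C; H2O quench, NH4Cl wash
Reagents that add atoms: vinylmagnesium bromide (3), C=C[Mg]Br
Why: Grignard 1,2-addition to the methyl ketone, the usual entry to C15 vinyl carbinols; addition at low temperature outruns γ-deprotonation so C6 is kept, and the new carbinol centre is a mixture that is erased in step 5.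

**Step 3**
Reactants: 4 vinyl carbinol
Product: 5 (4R)-4-[(1E)-3-hydroxy-3-methylpenta-1,4-dien-1-yl]-3,5,5-trimethylcyclohex-2-en-1-one
Conditions: Rh2(C6H10NO)4 [dirhodium tetrakis(caprolactamate)] (1 mol%), t-BuOOH (70% aq, 5 equiv), NaHCO3, CH2Cl2, rt
Reagents that add atoms: tert-butyl hydroperoxide, CC(C)(C)OO
Why: Kharasch-type radical allylic C-H oxidation by tert-butylperoxyl radicals: the ring CH2 at C3 is the only unhindered allylic methylene (C6-H is shielded by the gem-dimethyl group, the 5-methyl group and the chain), as in the known oxidation of α-ionone and its ketal to the 3-oxo compounds; the tertiary alcohol cannot be oxidised or transposed without chromium, the buffered medium does not enolise C6, and no new stereocentre is formed.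

**Step 4**
Reactants: 5 ring enone
Product: 6 (1S,4R)-4-[(1E)-3-hydroxy-3-methylpenta-1,4-dien-1-yl]-3,5,5-trimethylcyclohex-2-en-1-ol (carotenoid 3S,6R; ring OH cis to the chain)
Conditions: (R)-2-methyl-CBS-oxazaborolidine (0.5 equiv), catecholborane (3 equiv), toluene, −78 °C; aq NaOH work-up; chromatography
Reagents that add atoms: none
Why: Corey–Bakshi–Shibata reduction: the oxazaborolidine–borane complex binds the ring ketone and delivers hydride to one face under catalyst control (ring-alkenyl arm as the large group), setting C3 as S and overriding the substrate's bias toward the trans alcohol; catecholborane gives 1,2-reduction without hydroborating the alkenes, and the minor 3,6-trans diol is removed by chromatography.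

**Step 5**
Reactants: 6 cis-diol; 7 triphenylphosphine
Product: 8 [(2E,4E)-5-[(1R,4S)-4-hydroxy-2,6,6-trimethylcyclohex-2-en-1-yl]-3-methylpenta-2,4-dien-1-yl]triphenylphosphonium chloride
Conditions: 7 (1.05 equiv), HCl (4 M in dioxane, 1.05 equiv), CH2Cl2, 0 °C to rt, 3 h; precipitate with EtOAc
Reagents that add atoms: triphenylphosphine (7), c1ccc(cc1)P(c1ccccc1)c1ccccc1; hydrogen chloride, Cl
Why: SN1-type allylic transposition used for C15 Wittig salts: the acid ionises only the tertiary, doubly allylic carbinol to a pentadienyl cation that PPh3 captures at the unhindered terminal carbon to give the conjugated dienyl salt, while the secondary ring allylic alcohol ionises far more slowly at 0 °C in a non-nucleophilic solvent, so C3 and C6 are kept.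

**Step 6**
Reactants: 8 ε-ring C15 phosphonium chloride
Product: 9 [(2E,4E)-5-[(1R,2R,5S,6S)-5-hydroxy-1,3,3-trimethyl-7-oxabicyclo[4.1.0]heptan-2-yl]-3-methylpenta-2,4-dien-1-yl]triphenylphosphonium chloride (carotenoid 3S,4S,5R,6R; epoxide oxygen cis to 3-OH and chain)
Conditions: mCPBA (1.05 equiv), NaHCO3, CH2Cl2, 0 °C
Reagents that add atoms: m-chloroperoxybenzoic acid, OOC(=O)c1cccc(Cl)c1
Why: Prilezhaev epoxidation with Henbest hydroxyl direction: the trisubstituted ring alkene is the most electron-rich (the diene is deactivated by the allylic phosphonium group and chloride is not oxidised), and the peracid is delivered syn to the 3-OH, the face also preferred in α-ionone-type rings (anti to the axial C1 methyl), setting 4S,5R.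

**Step 7**
Reactants: 9 epoxy phosphonium chloride; 10 (2E,4E,6E)-2,7-dimethylocta-2,4,6-trienedial
Product: 13 (3S,4R)-3,4-dihydroxy-12'-apo-β-caroten-12'-al, via epoxy ylide 11 (not isolated), via epoxy aldehyde 12 (not isolated)
Conditions: 10 (2.5 equiv), NaOMe (1.2 equiv), MeOH/CH2Cl2, 0 °C to rt; then NaOMe (2 equiv), 40 °C; excess 10 recovered
Reagents that add atoms: (2E,4E,6E)-2,7-dimethylocta-2,4,6-trienedial (10), O=C/C(C)=C/C=C/C=C(C)/C=O
Why: Wittig olefination of the semi-stabilised allylic ylide with one aldehyde of the excess symmetrical dial builds C11=C12, after which methoxide removes the C6-H now vinylogously acidified by the polyenal and the extended enolate expels the anti-periplanar C5-O bond (vinylogous E1cB, the base-induced opening known for α-ionone 4,5-epoxide to 4-hydroxy-β-ionone), creating the β-ring C5=C6 bond and leaving the C4-O bond cis to 3-OH (3S,4R) without touching either carbinol centre.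

**Step 8**
Reactants: 13 C25 dihydroxy aldehyde; 8 ε-ring C15 phosphonium chloride
Product: 15 (3S,4R,3'S,6'R)-β,ε-carotene-3,4,3'-triol (CNP0191612.2), via ylide 14 (not isolated)
Conditions: 8 (1.2 equiv), NaOMe (1.5 equiv), MeOH/CH2Cl2, 0 °C to rt; then EtOH/heptane reflux (Z to E isomerisation), crystallisation
Reagents that add atoms: none
Why: Wittig olefination of the allylic ylide with the polyenal forms C11'=C12' in the presence of the free hydroxyl groups, as in hydroxy-carotenoid syntheses; the ε-ring C6'-H is not acidified in the carbonyl-free C40 polyene so 6'R survives the base, and thermal equilibration gives the all-E isomer with no stereocentre changed.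

**Compound list**
1 | (3E,5E)-pseudoionone, (3E,5E)-6,10-dimethylundeca-3,5,9-trien-2-one | CC(=O)/C=C/C=C(C)/CCC=C(C)C | starting material
2 | (R)-α-ionone, (3E)-4-[(1R)-2,6,6-trimethylcyclohex-2-en-1-yl]but-3-en-2-one | CC1=CCCC(C)(C)[C@H]1/C=C/C(C)=O | intermediate
3 | vinylmagnesium bromide (CH2=CHMgBr) | C=C[Mg]Br | starting material
4 | (1E)-3-methyl-1-[(1R)-2,6,6-trimethylcyclohex-2-en-1-yl]penta-1,4-dien-3-ol, both carbinol epimers | CC1=CCCC(C)(C)[C@H]1/C=C/C(C)(O)C=C | intermediate
5 | (4R)-4-[(1E)-3-hydroxy-3-methylpenta-1,4-dien-1-yl]-3,5,5-trimethylcyclohex-2-en-1-one | CC1=CC(=O)CC(C)(C)[C@H]1/C=C/C(C)(O)C=C | intermediate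
6 | (1S,4R)-4-[(1E)-3-hydroxy-3-methylpenta-1,4-dien-1-yl]-3,5,5-trimethylcyclohex-2-en-1-ol, ring OH cis to chain | CC1=C[C@@H](O)CC(C)(C)[C@H]1/C=C/C(C)(O)C=C | intermediate
7 | triphenylphosphine | c1ccc(cc1)P(c1ccccc1)c1ccccc1 | starting material
8 | [(2E,4E)-5-[(1R,4S)-4-hydroxy-2,6,6-trimethylcyclohex-2-en-1-yl]-3-methylpenta-2,4-dien-1-yl]triphenylphosphonium chloride | CC1=C[C@@H](O)CC(C)(C)[C@H]1/C=C/C(C)=C/C[P+](c2ccccc2)(c2ccccc2)c2ccccc2.[Cl-] | intermediate
9 | [(2E,4E)-5-[(1R,2R,5S,6S)-5-hydroxy-1,3,3-trimethyl-7-oxabicyclo[4.1.0]heptan-2-yl]-3-methylpenta-2,4-dien-1-yl]triphenylphosphonium chloride | C[C@]12O[C@H]1[C@@H](O)CC(C)(C)[C@H]2/C=C/C(C)=C/C[P+](c3ccccc3)(c3ccccc3)c3ccccc3.[Cl-] | intermediate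
10 | (2E,4E,6E)-2,7-dimethylocta-2,4,6-trienedial | O=C/C(C)=C/C=C/C=C(C)/C=O | starting material
11 | epoxy ylide, the triphenylphosphorane from 9 | C[C@]12O[C@H]1[C@@H](O)CC(C)(C)[C@H]2/C=C/C(C)=C/C=P(c3ccccc3)(c3ccccc3)c3ccccc3 | intermediate
12 | epoxy aldehyde, (2E,4E,6E,8E,10E,12E)-13-[(1R,2R,5S,6S)-5-hydroxy-1,3,3-trimethyl-7-oxabicyclo[4.1.0]heptan-2-yl]-2,7,11-trimethyltrideca-2,4,6,8,10,12-hexaenal | C[C@]12O[C@H]1[C@@H](O)CC(C)(C)[C@H]2/C=C/C(C)=C/C=C/C(C)=C/C=C/C=C(C)/C=O | intermediate
13 | (3S,4R)-3,4-dihydroxy-12'-apo-β-caroten-12'-al, (2E,4E,6E,8E,10E,12E)-13-[(3R,4S)-3,4-dihydroxy-2,6,6-trimethylcyclohex-1-en-1-yl]-2,7,11-trimethyltrideca-2,4,6,8,10,12-hexaenal | O=C/C(C)=C/C=C/C=C(C)/C=C/C=C(C)/C=C/C1=C(C)[C@@H](O)[C@@H](O)CC1(C)C | intermediate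
14 | ylide, the triphenylphosphorane from 8 | CC1=C[C@@H](O)CC(C)(C)[C@H]1/C=C/C(C)=C/C=P(c2ccccc2)(c2ccccc2)c2ccccc2 | intermediate
15 | (3S,4R,3'S,6'R)-β,ε-carotene-3,4,3'-triol | CC1=C[C@@H](O)CC(C)(C)[C@H]1/C=C/C(C)=C/C=C/C(C)=C/C=C/C=C(C)/C=C/C=C(C)/C=C/C1=C(C)[C@@H](O)[C@@H](O)CC1(C)C | target

**Step count**
Total steps: 8. Longest linear sequence: 8 (steps 1 to 8; salt 8 feeds both step 6 and step 8).

**Steps most likely to fail**

Step 1 (enantioselective cyclisation; reactivity of the dienone and the level of ee are untested). The fallback sets out from 1 and comes back at 6. Pseudoionone 1 is cyclised with 85% H3PO4, the classical racemic ε-type ring closure, to racemic α-ionone F1. Vinylmagnesium bromide addition and the rhodium/t-BuOOH oxidation are run unchanged on the racemate, giving racemic vinyl carbinol F2 and racemic 3-oxo vinyl carbinol F3. The CBS reduction then serves as a reagent-controlled resolution: the 6R half gives 6, and the 6S half gives the 3,6-trans diol F4, which is separated by chromatography and discarded. Stereocontrol at C6 moves from asymmetric catalysis to diastereomer separation, with a 50% yield ceiling.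

Step 3 (allylic oxidation next to a tertiary bis-allylic alcohol and three alkenes). The fallback sets out from 2 and comes back at 6. The carbonyl is masked first: ethylene glycol, HC(OMe)3 and pyridinium p-toluenesulfonate convert 2 into (R)-α-ionone ethylene ketal F5. The ketal is oxidised at C3 with t-BuOOH/aq NaOCl, K2CO3 in MeCN at 0 °C (conditions established for this ketal) to the 3-oxo ketal F6. CBS reduction as in step 4 gives the cis-hydroxy ketal F7. Pyridinium p-toluenesulfonate in wet acetone releases (3S,6R)-3-hydroxy-α-ionone F8. Vinylmagnesium bromide (2.5 equiv) then gives 6. The vinyl group is added last, at a cost of two extra steps.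

Step 4 (catalyst control has to beat the substrate's preference for the trans alcohol). The fallback sets out from 5 and comes back at 6. Substrate control is used instead: LiBH(s-Bu)3 in THF at −78 °C attacks anti to the axial C1 methyl and gives the 3,6-trans diol F9. C3 is then inverted by a Mitsunobu reaction (4-nitrobenzoic acid, PPh3, diisopropyl azodicarboxylate; the tertiary alcohol does not react) to the 4-nitrobenzoate F10. Methanolysis with K2CO3 in MeOH gives 6.

Further compounds
F1 | step 1 | racemic α-ionone, (3E)-4-(2,6,6-trimethylcyclohex-2-en-1-yl)but-3-en-2-one | CC1=CCCC(C)(C)C1/C=C/C(C)=O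
F2 | step 1 | racemic vinyl carbinol, (1E)-3-methyl-1-(2,6,6-trimethylcyclohex-2-en-1-yl)penta-1,4-dien-3-ol | CC1=CCCC(C)(C)C1/C=C/C(C)(O)C=C
F3 | step 1 | racemic 3-oxo vinyl carbinol, 4-[(1E)-3-hydroxy-3-methylpenta-1,4-dien-1-yl]-3,5,5-trimethylcyclohex-2-en-1-one | CC1=CC(=O)CC(C)(C)C1/C=C/C(C)(O)C=C
F4 | step 1 | 3,6-trans diol, (1S,4S)-4-[(1E)-3-hydroxy-3-methylpenta-1,4-dien-1-yl]-3,5,5-trimethylcyclohex-2-en-1-ol | CC1=C[C@@H](O)CC(C)(C)[C@@H]1/C=C/C(C)(O)C=C
F5 | step 3 | (R)-α-ionone ethylene ketal, 2-methyl-2-[(E)-2-[(1R)-2,6,6-trimethylcyclohex-2-en-1-yl]ethenyl]-1,3-dioxolane | CC1=CCCC(C)(C)[C@H]1/C=C/C2(C)OCCO2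
F6 | step 3 | 3-oxo ketal, (4R)-3,5,5-trimethyl-4-[(E)-2-(2-methyl-1,3-dioxolan-2-yl)ethenyl]cyclohex-2-en-1-one | CC1=CC(=O)CC(C)(C)[C@H]1/C=C/C2(C)OCCO2
F7 | step 3 | cis-hydroxy ketal, (1S,4R)-3,5,5-trimethyl-4-[(E)-2-(2-methyl-1,3-dioxolan-2-yl)ethenyl]cyclohex-2-en-1-ol | CC1=C[C@@H](O)CC(C)(C)[C@H]1/C=C/C2(C)OCCO2
F8 | step 3 | (3S,6R)-3-hydroxy-α-ionone, (3E)-4-[(1R,4S)-4-hydroxy-2,6,6-trimethylcyclohex-2-en-1-yl]but-3-en-2-one | CC1=C[C@@H](O)CC(C)(C)[C@H]1/C=C/C(C)=O
F9 | step 4 | 3,6-trans diol, (1R,4R)-4-[(1E)-3-hydroxy-3-methylpenta-1,4-dien-1-yl]-3,5,5-trimethylcyclohex-2-en-1-ol | CC1=C[C@H](O)CC(C)(C)[C@H]1/C=C/C(C)(O)C=C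
F10 | step 4 | 4-nitrobenzoate, (1S,4R)-4-[(1E)-3-hydroxy-3-methylpenta-1,4-dien-1-yl]-3,5,5-trimethylcyclohex-2-en-1-yl 4-nitrobenzoate | CC1=C[C@@H](OC(=O)c2ccc(cc2)[N+](=O)[O-])CC(C)(C)[C@H]1/C=C/C(C)(O)C=C
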